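**Strategy.** The route rests on cutting the bond between the guaiacyl ring and C3 of the tetrahydrofuro[3,4-c]furan-1-one core. C3 is the γ-carbon of the lactone and is bonded to the ring oxygen O2, so it can be taken to the acylal level and ionised to a bicyclic acyloxocarbenium ion. In one operation an aryl group is transferred from boron to this cation on the convex face of the cis-fused bicycle, which forms the bond and sets the C3 stereocentre (aryl exo). The precursor is the 3-acetoxy lactone that already carries the protected catechol ring; it is reached from (S)-4-vinylbutyrolactone by aldol, alkene cleavage and an acid-mediated ring-chain isomerisation.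

Key step: step 6

Remark: bicycle atoms are numbered as in tetrahydro-1H,3H-furo[3,4-c]furan-1-one (C1 carbonyl, O2, C3, C3a, C4, O5, C6, C6a) and TBS is tert-butyldimethylsilyl; the carbinol carbon of 5 and 6 and the acylal carbon of 7 and 8 are carried as epimer mixtures (undefined in the SMILES) because each is ionised before its configuration is set.

**Step 1**
Reactants: 1 furan-2(5H)-one; 2 potassium vinyltrifluoroborate
Product: 3 (S)-4-vinyldihydrofuran-2(3H)-one
Conditions: [Rh(cod)2]BF4 (3 mol%), (S)-BINAP (3.3 mol%), toluene/H2O (4:1), 100 °C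
Reagents that add atoms: none
Why: Hayashi–Miyaura rhodium-catalysed asymmetric 1,4-addition, in which the vinyl–Rh(I)/(S)-BINAP species adds to one enantioface of the butenolide and water protonates the rhodium enolate, so the ligand sets the single stereocentre ((S)-BINAP is the hand that the usual enantioface model for cyclic enones and unsaturated lactones predicts for the (S)-lactone).

**Step 2**
Reactants: 3 (S)-4-vinyldihydrofuran-2(3H)-one; 4 3,4-bis(tert-butyldimethylsilyloxy)benzaldehyde
Product: 5 (3S,4R)-3-{[3,4-bis(TBSO)phenyl](hydroxy)methyl}-4-vinyldihydrofuran-2(3H)-one (3,4-trans; carbinol epimers)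
Conditions: LDA (1.1 equiv), THF, −78 °C; then 4, −78 °C; sat. aq. NH4Cl at −78 °C
Reagents that add atoms: none
Why: Lithium enolate aldol addition in which the lactone enolate takes the aldehyde on the face anti to the 4-vinyl group, which sets C3 trans to C4, while the carbinol centre is left uncontrolled because it is ionised in step 4.

**Step 3**
Reactants: 5 (3S,4R)-3-{[3,4-bis(TBSO)phenyl](hydroxy)methyl}-4-vinyldihydrofuran-2(3H)-one
Product: 6 (3R,4S)-4-{[3,4-bis(TBSO)phenyl](hydroxy)methyl}-5-oxotetrahydrofuran-3-carbaldehyde (3,4-trans; carbinol epimers)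
Conditions: K2OsO4·2H2O (2 mol%), NaIO4 (4 equiv), 2,6-lutidine, dioxane/H2O (3:1), rt
Reagents that add atoms: sodium periodate [Na+].[O-]I(=O)(=O)=O (terminal oxidant that supplies the aldehyde oxygen through the osmium catalyst); water O
Why: Lemieux–Johnson oxidation cleaves only the terminal alkene under lutidine-buffered conditions that should leave the aryl silyl ethers, the benzylic alcohol and both ring stereocentres untouched, the trans arrangement also being the thermodynamically preferred one at the new α-formyl centre.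

**Step 4**
Reactants: 6 (3R,4S)-4-{[3,4-bis(TBSO)phenyl](hydroxy)methyl}-5-oxotetrahydrofuran-3-carbaldehyde
Product: 8 (3aR,6S,6aS)-3-acetoxy-6-[3,4-bis(TBSO)phenyl]tetrahydro-1H,3H-furo[3,4-c]furan-1-one (C3 epimers), via hydroxy lactone 7 (not isolated)
Conditions: TsOH·H2O (10 mol%), MeCN/H2O (20:1), 0 °C → rt; then solvent exchange, Ac2O, pyridine, DMAP (cat.), CH2Cl2, 0 °C
Reagents that add atoms: acetic anhydride CC(=O)OC(C)=O
Why: Acid-mediated ring–chain isomerisation of the type established for α,β-bis(hydroxybenzyl)butyrolactones: the hydrate of the formyl group takes over the lactone acyl group (transacylation to the five-membered hydroxy lactone), the primary alcohol released captures the 3,4-bis(silyloxy)benzylic cation in a 5-exo SN1 cycloetherification that is forced to be cis-fused by the trans relation of C3 and C4 in 6 and places the aryl group exo (anti to the C1 carbonyl across C6a) under kinetic control, and routine acetylation of the lactol hydroxyl then gives the acylal.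

**Step 5**
Reactants: 9 2-methoxy-4-(4,4,5,5-tetramethyl-1,3,2-dioxaborolan-2-yl)phenol (4-hydroxy-3-methoxyphenylboronic acid pinacol ester)
Product: 10 potassium trifluoro(4-hydroxy-3-methoxyphenyl)borate
Conditions: KHF2 (4.5 equiv), MeOH/H2O, rt
Reagents that add atoms: potassium hydrogen difluoride [K+].[F-].F
Why: Fluoride exchange at boron with KHF2 displaces pinacol and should give the crystalline trifluoroborate, the salt that releases an aryldifluoroborane under BF3.

**Step 6**
Reactants: 8 (3aR,6S,6aS)-3-acetoxy-6-[3,4-bis(TBSO)phenyl]tetrahydro-1H,3H-furo[3,4-c]furan-1-one; 10 potassium trifluoro(4-hydroxy-3-methoxyphenyl)borate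
Product: 11 (3S,3aR,6S,6aS)-6-[3,4-bis(TBSO)phenyl]-3-(4-hydroxy-3-methoxyphenyl)tetrahydro-1H,3H-furo[3,4-c]furan-1-one
Conditions: 10 (1.3 equiv), BF3·OEt2 (2 equiv), CH2Cl2/MeCN, −40 → 0 °C
Reagents that add atoms: none
Why: Proposed new method: BF3 removes fluoride from 10 to give the aryldifluoroborane, which takes up the acetate of 8 as it ionises; the ion pair of the bicyclic acyloxocarbenium ion (C3=O2+) and the aryl(acetoxy)difluoroborate then collapses by ipso transfer of the aryl group from boron to C3. The closest known reaction types are the BF3-promoted coupling of potassium aryltrifluoroborates with O,O- and N,O-acetals through oxocarbenium and N-acyliminium ions and the Friedel–Crafts arylation of γ-hydroxy and γ-acyloxy lactones; an acylal on a saturated lactone as the partner of an aryl boron ate complex is the element without direct precedent. No ring is closed in this step. The new stereocentre C3 is set by the substrate: the planar cation is attacked on the convex face of the cis-fused bicycle, anti to the C3a–C4 bond, so the aryl group ends cis to H-3a (exo), as the target requires. The step needs site selectivity between the acylal C3–OAc and the benzylic ether C6–O5 and positional selectivity on the arene; acetate is the better leaving group at low temperature and a transient opening at C6 would reclose on the same exo face, while boron at the carbon para to the free hydroxyl fixes the point of attachment.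

**Step 7**
Reactants: 11 (3S,3aR,6S,6aS)-6-[3,4-bis(TBSO)phenyl]-3-(4-hydroxy-3-methoxyphenyl)tetrahydro-1H,3H-furo[3,4-c]furan-1-one
Product: 12 (3S,3aR,6S,6aS)-6-(3,4-dihydroxyphenyl)-3-(4-hydroxy-3-methoxyphenyl)tetrahydro-1H,3H-furo[3,4-c]furan-1-one
Conditions: Et3N·3HF, THF, 0 °C → rt
Reagents that add atoms: none
Why: Fluoride-mediated cleavage of the two aryl silyl ethers under mildly acidic, buffered conditions should avoid catecholate oxidation and leave the lactone, both benzylic C–O bonds and all four stereocentres untouched.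

**Compound list**
1 | furan-2(5H)-one | O=C1OCC=C1 | starting material
2 | potassium vinyltrifluoroborate | [K+].C=C[B-](F)(F)F | starting material
3 | (S)-4-vinyldihydrofuran-2(3H)-one | C=C[C@H]1COC(=O)C1 | intermediate
4 | 3,4-bis(tert-butyldimethylsilyloxy)benzaldehyde | O=Cc1ccc(O[Si](C)(C)C(C)(C)C)c(O[Si](C)(C)C(C)(C)C)c1 | starting material
5 | (3S,4R)-3-{[3,4-bis(TBSO)phenyl](hydroxy)methyl}-4-vinyldihydrofuran-2(3H)-one (3,4-trans; carbinol epimers) | C=C[C@H]1COC(=O)[C@@H]1C(O)c1ccc(O[Si](C)(C)C(C)(C)C)c(O[Si](C)(C)C(C)(C)C)c1 | intermediate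
6 | (3R,4S)-4-{[3,4-bis(TBSO)phenyl](hydroxy)methyl}-5-oxotetrahydrofuran-3-carbaldehyde (3,4-trans; carbinol epimers) | O=C[C@H]1COC(=O)[C@@H]1C(O)c1ccc(O[Si](C)(C)C(C)(C)C)c(O[Si](C)(C)C(C)(C)C)c1 | intermediate
7 | (3aR,6S,6aS)-6-[3,4-bis(TBSO)phenyl]-3-hydroxytetrahydro-1H,3H-furo[3,4-c]furan-1-one (cis-fused; aryl exo; C3 epimers) | OC1OC(=O)[C@H]2[C@@H]1CO[C@@H]2c1ccc(O[Si](C)(C)C(C)(C)C)c(O[Si](C)(C)C(C)(C)C)c1 | intermediate
8 | (3aR,6S,6aS)-3-acetoxy-6-[3,4-bis(TBSO)phenyl]tetrahydro-1H,3H-furo[3,4-c]furan-1-one (C3 epimers) | CC(=O)OC1OC(=O)[C@H]2[C@@H]1CO[C@@H]2c1ccc(O[Si](C)(C)C(C)(C)C)c(O[Si](C)(C)C(C)(C)C)c1 | intermediate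
9 | 2-methoxy-4-(4,4,5,5-tetramethyl-1,3,2-dioxaborolan-2-yl)phenol | COc1cc(B2OC(C)(C)C(C)(C)O2)ccc1O | starting material
10 | potassium trifluoro(4-hydroxy-3-methoxyphenyl)borate | [K+].COc1cc([B-](F)(F)F)ccc1O | intermediate
11 | (3S,3aR,6S,6aS)-6-[3,4-bis(TBSO)phenyl]-3-(4-hydroxy-3-methoxyphenyl)tetrahydro-1H,3H-furo[3,4-c]furan-1-one | COc1cc([C@H]2OC(=O)[C@H]3[C@@H]2CO[C@@H]3c2ccc(O[Si](C)(C)C(C)(C)C)c(O[Si](C)(C)C(C)(C)C)c2)ccc1O | intermediate
12 | (3S,3aR,6S,6aS)-6-(3,4-dihydroxyphenyl)-3-(4-hydroxy-3-methoxyphenyl)tetrahydro-1H,3H-furo[3,4-c]furan-1-one (CNP0268159.1) | COc1cc([C@H]2OC(=O)[C@H]3[C@@H]2CO[C@@H]3c2ccc(O)c(O)c2)ccc1O | target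

Total step count: 7
Longest linear sequence: 6 steps (1, 2, 3, 4, 6, 7)

**Steps most likely to fail**

Step 6 (Proposed new method). Ionisation of the acylal may be too slow relative to protodeboronation of the electron-rich aryl donor. The benzylic ether at C6 may also ionise competitively and be arylated, and exo selectivity may erode if the product lactone re-ionises. The fallback sets out from hydroxy lactone 7 (isolated when the acetylation of step 4 is left out) and comes back to the route at 12. It moves the stereo-determining event from aryl delivery to hydride delivery and uses no Lewis acid. Oxidation of the lactol with TEMPO (cat.)/PhI(OAc)2 in CH2Cl2 should give the cyclic anhydride (3aS,4S,6aR)-4-[3,4-bis(TBSO)phenyl]tetrahydro-1H,3H-furo[3,4-c]furan-1,3-dione F1. The Grignard reagent [4-(TBSO)-3-methoxyphenyl]magnesium bromide F2 is made from commercial (4-bromo-2-methoxyphenoxy)(tert-butyl)dimethylsilane and magnesium in THF. It is added at −78 °C and should attack the less hindered carbonyl, the one remote from the aryl-bearing carbon, to give the keto acid (2S,3S,4R)-2-[3,4-bis(TBSO)phenyl]-4-[4-(TBSO)-3-methoxybenzoyl]tetrahydrofuran-3-carboxylic acid F3. Reduction of the aryl ketone with NaBH4 in MeOH at −40 °C is expected to follow Felkin–Anh control, with the ring carbon that bears the carboxylate as the large group anti to hydride; a Corey–Bakshi–Shibata reduction is the reagent-controlled variant. This should give the (S)-carbinol hydroxy acid F4, which closes on acidification to the tris-silyl lactone F5 with the aryl group exo. The conditions of step 7 then give 12.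

Step 4. Acid-induced dehydration of the β-hydroxy lactone (loss of H-3 from the benzylic cation) may outrun the acyl shift that frees the primary alcohol, and the α-formyl centre may epimerise under acid. The fallback sets out from aldehyde 6 and comes back to the route at 12. The Grignard reagent F2 (2.2 equiv, THF, −78 °C; the first equivalent deprotonates the carbinol) should add to the aldehyde much faster than to the lactone and give the bis(hydroxybenzyl) lactone (3S,4R)-3-{[3,4-bis(TBSO)phenyl](hydroxy)methyl}-4-{[4-(TBSO)-3-methoxyphenyl](hydroxy)methyl}dihydrofuran-2(3H)-one F6. Catalytic TsOH in CH2Cl2 at 0 °C then triggers the known translactonisation–cycloetherification of such diol lactones. Here the new secondary benzylic hydroxyl is a permanent acyl acceptor, so the primary alcohol is free before the cation forms and no aldehyde remains to epimerise. The product is the tris-silyl lactone F5, which is deprotected as in step 7.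

Step 1. Slow transmetalation with protodeboronation or polymerisation of the vinyl donor, and hydrolytic or thermal loss of the butenolide at the temperature the rhodium catalyst needs, may limit conversion; enantioselectivity may also erode. The fallback sets out from 1 and comes back to the route at 3. Copper-catalysed conjugate addition of vinylmagnesium bromide (CuI cat., THF, −78 °C) should give racemic 4-vinyldihydrofuran-2(3H)-one F7. Ring opening with (S)-1-phenylethylamine gives two diastereomeric hydroxy amides, from which (S)-3-(hydroxymethyl)-N-[(S)-1-phenylethyl]pent-4-enamide F8 is separated by crystallisation or chromatography. Hot aqueous H2SO4/dioxane then relactonises F8 to 3 and returns the amine.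

Further compounds
F1 | step 6 | (3aS,4S,6aR)-4-[3,4-bis(TBSO)phenyl]tetrahydro-1H,3H-furo[3,4-c]furan-1,3-dione | O=C1OC(=O)[C@H]2[C@@H]1CO[C@@H]2c1ccc(O[Si](C)(C)C(C)(C)C)c(O[Si](C)(C)C(C)(C)C)c1
F2 | step 6 | [4-(tert-butyldimethylsilyloxy)-3-methoxyphenyl]magnesium bromide | COc1cc([Mg]Br)ccc1O[Si](C)(C)C(C)(C)C
F3 | step 6 | (2S,3S,4R)-2-[3,4-bis(TBSO)phenyl]-4-[4-(TBSO)-3-methoxybenzoyl]tetrahydrofuran-3-carboxylic acid | OC(=O)[C@H]1[C@@H](C(=O)c2ccc(O[Si](C)(C)C(C)(C)C)c(OC)c2)CO[C@@H]1c1ccc(O[Si](C)(C)C(C)(C)C)c(O[Si](C)(C)C(C)(C)C)c1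
F4 | step 6 | (2S,3S,4R)-2-[3,4-bis(TBSO)phenyl]-4-{(S)-hydroxy[4-(TBSO)-3-methoxyphenyl]methyl}tetrahydrofuran-3-carboxylic acid | OC(=O)[C@H]1[C@@H]([C@H](O)c2ccc(O[Si](C)(C)C(C)(C)C)c(OC)c2)CO[C@@H]1c1ccc(O[Si](C)(C)C(C)(C)C)c(O[Si](C)(C)C(C)(C)C)c1
F5 | step 6 | (3S,3aR,6S,6aS)-6-[3,4-bis(TBSO)phenyl]-3-[4-(TBSO)-3-methoxyphenyl]tetrahydro-1H,3H-furo[3,4-c]furan-1-one | COc1cc([C@H]2OC(=O)[C@H]3[C@@H]2CO[C@@H]3c2ccc(O[Si](C)(C)C(C)(C)C)c(O[Si](C)(C)C(C)(C)C)c2)ccc1O[Si](C)(C)C(C)(C)C
F6 | step 4 | (3S,4R)-3-{[3,4-bis(TBSO)phenyl](hydroxy)methyl}-4-{[4-(TBSO)-3-methoxyphenyl](hydroxy)methyl}dihydrofuran-2(3H)-one (carbinol epimers) | COc1cc(C(O)[C@H]2COC(=O)[C@@H]2C(O)c2ccc(O[Si](C)(C)C(C)(C)C)c(O[Si](C)(C)C(C)(C)C)c2)ccc1O[Si](C)(C)C(C)(C)C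
F7 | step 1 | racemic 4-vinyldihydrofuran-2(3H)-one | C=CC1COC(=O)C1
F8 | step 1 | (S)-3-(hydroxymethyl)-N-[(S)-1-phenylethyl]pent-4-enamide | C=C[C@@H](CO)CC(=O)N[C@@H](C)c1ccccc1
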